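## Retrosynthetic overview

1. Target 30 ⇐ ketone 27 (C-2′ hydroxylation, chelation-controlled reduction) ⇐ exo-methylene 21 + epoxy enone 25 (radical Giese coupling builds quaternary C-10; C-5=C-6 by late dehydration).
2. 21 ⇐ enone-ketone 16 by two methylenations, enone reduction (C-11, C-12) and hydrogenation (C-15).
3. Ring B: 16 ⇐ spiro-1,3-dione 13 by intramolecular aldol condensation C-11→C-12, which also fixes C-4.
4. Ring D and spiro C-4 (key step): 13 ⇐ ring-A ketone 9 + 1,2-bis(silyloxy)cyclobutene by geminal acylation, a 1,2-acyl shift that expands a cyclobutanone to a cyclopentane-1,3-dione.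
5. Rings A and C: 9 ⇐ cyclopentenone + Me2Zn + aldehyde 5 (conjugate addition–aldol; C-1, C-5); 5 ⇐ 3-methylcyclopentenone (conjugate vinylation; C-7). Ring order: C, A, D, B.

Atom labels used in names: ring A = C-1(Me)–C-2–C-3–C-4(spiro)–C-5; ring B = C-4, C-5, C-6, C-7(Me), C-11, C-12; ring C = C-7–C-8–C-9–C-10(Me, side chain)–C-11; ring D = C-4, C-12, C-13, C-14, C-15(Me); side chain C-1′ to C-5′ from C-10 (epoxide at C-4′/C-5′).

Assumption: in steps 1, 3 and 15 whichever antipode of the chiral ligand or reagent gives the drawn configuration is used; the sense of induction is confirmed on the first run.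

## Route

Step 1
Reactants: 1 3-methylcyclopent-2-en-1-one
Product: 3 (R)-3-ethenyl-3-methylcyclopent-1-en-1-yl acetate, via magnesium enolate 2 (not isolated)
Conditions: CH2=CHMgBr (1.3 equiv), Cu(OTf)2 (3 mol%), chiral imidazolinium salt L1 (NHC precursor, 4 mol%), Et2O, 0 °C; then Ac2O (2 equiv), 0 → 20 °C
Reagents that add atoms: vinylmagnesium bromide C=C[Mg]Br; acetic anhydride CC(=O)OC(C)=O
Why: Cu–NHC-catalysed asymmetric conjugate addition of the Grignard reagent to the β-methyl enone builds the C-7 quaternary centre under ligand control, and O-acetylation of the regiodefined magnesium enolate stores the C-10 carbonyl as an enol acetate that is inert to the Lewis acid of step 5.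

Step 2
Reactants: 3 (R)-3-ethenyl-3-methylcyclopent-1-en-1-yl acetate
Product: 5 (S)-3-formyl-3-methylcyclopent-1-en-1-yl acetate, via ozonide 4 (not isolated)
Conditions: O3, CH2Cl2, −78 °C (Sudan Red 7B end point); then PPh3, −78 → 20 °C
Reagents that add atoms: ozone [O-][O+]=O
Why: Ozonolysis with reductive work-up is selective for the electron-rich monosubstituted vinyl group over the acetoxy-deactivated ring alkene, and the non-enolisable aldehyde keeps C-7 intact (the descriptor changes to S by priority only).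

Step 3
Reactants: 6 cyclopent-2-en-1-one; 5 (S)-3-formyl-3-methylcyclopent-1-en-1-yl acetate
Product: 9 (S)-3-methyl-3-{(R)-[(1S,2S)-2-methyl-5-oxocyclopentyl](triethylsilyloxy)methyl}cyclopent-1-en-1-yl acetate, via zinc enolate 7 (not isolated), via zinc aldolate 8 (not isolated)
Conditions: Me2Zn (1.3 equiv), Cu(OTf)2 (2 mol%), BINOL-based phosphoramidite L2 (4 mol%), toluene, −30 °C; then TESOTf (1.5 equiv), −30 → 0 °C
Reagents that add atoms: dimethylzinc C[Zn]C; triethylsilyl triflate CC[Si](CC)(CC)OS(=O)(=O)C(F)(F)F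
Why: Cu/phosphoramidite-catalysed asymmetric conjugate addition–aldol three-component coupling: methyl goes to C-1 under ligand control (S), the (E)-zinc enolate adds to 5 anti to that methyl through a Zimmerman–Traxler chair (C-5 trans to Me-1; anti aldol at C-6, whose minor epimer is removed and whose centre is destroyed in step 14), and silylation of the aldolate blocks retro-aldol.

Step 4
Reactants: 10 2-hydroxycyclobutan-1-one (racemic)
Product: 11 1,2-bis(trimethylsilyloxy)cyclobut-1-ene
Conditions: TMSOTf (2.3 equiv), Et3N (3 equiv), CH2Cl2, 0 → 20 °C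
Reagents that add atoms: trimethylsilyl triflate C[Si](C)(C)OS(=O)(=O)C(F)(F)F
Why: Exhaustive silylation of the acyloin (O-silylation, then silyl enol ether formation towards the oxygenated carbon) gives the enediol bis-silyl ether.

Step 5
Reactants: 9 TES-protected aldol ketone; 11 1,2-bis(trimethylsilyloxy)cyclobut-1-ene
Product: 13 (S)-3-{(R)-hydroxy[(6R,7S)-7-methyl-1,4-dioxospiro[4.4]nonan-6-yl]methyl}-3-methylcyclopent-1-en-1-yl acetate, via cyclobutanone adduct 12 (not isolated)
Conditions: 11 (3 equiv), BF3·OEt2 (2 equiv), CH2Cl2, −78 °C; then CF3CO2H (20 equiv), −78 → 20 °C; aq NaHCO3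
Reagents that add atoms: none
Why: Geminal acylation: Mukaiyama aldol addition of 11 to the BF3-activated C-4 ketone, then acid ionisation of the tertiary C-4–O bond with 1,2-shift of the ring acyl carbon (pinacol-type ring expansion of the cyclobutanone to a cyclopentane-1,3-dione) makes C-4 quaternary and forms ring D; the two acyl arms are identical, so C-4 is not yet stereogenic and needs no selectivity, and the acid also removes the TES group.

Step 6
Reactants: 13 spiro-dione enol acetate
Product: 16 (1S,4R,5R,6R,7S)-6-hydroxy-1,7-dimethyl tetracyclic 11(12)-ene-10,15-dione (rings A–D closed; enone C-10/C-11=C-12; ketone C-15), via triketone 14 (not isolated), via aldol 15 (not isolated)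
Conditions: pyrrolidine (1.5 equiv), AcOH (1.5 equiv), MeCN, 20 °C then 60 °C
Reagents that add atoms: none
Why: Proposed new method: amine-triggered enol-ester unmasking with desymmetrising enamine aldol condensation; pyrrolidine is N-acetylated by the enol acetate (enol esters are acyl donors towards amines), which releases ketone 14 and pyrrolidinium acetate, these form the enamines of the C-10 ketone, of which only the C-10=C-11 isomer can reach a dione carbonyl through a six-membered chair, it adds to the carbonyl that lies cis to C-6 on ring A (cis-hydrindane-type closure), which makes the C-11–C-12 bond and ring B and turns C-4 into a defined stereocentre, and E1cB loss of water from aldol 15 pulls the reversible steps to the enone; closest known reaction type: amine-mediated intramolecular aldol condensation of 2,2-disubstituted cyclopentane-1,3-diones (Hajos–Parrish and Wieland–Miescher ketone syntheses) combined with aminolysis of enol esters.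

Step 7
Reactants: 16 tetracyclic ene-dione
Product: 17 (1S,4S,5R,6R,7S)-6-hydroxy-1,7-dimethyl-15-methylidene tetracyclic 11(12)-en-10-one
Conditions: Ph3PCH3Br (3.5 equiv), KHMDS (3.3 equiv), THF, 0 °C; then 16, 0 → 50 °C
Reagents that add atoms: methyltriphenylphosphonium bromide C[P+](c1ccccc1)(c1ccccc1)c1ccccc1.[Br-]
Why: Wittig methylenation with salt-free ylide is chemoselective for the saturated C-15 cyclopentanone over the conjugated, fully substituted C-10 enone carbonyl (the C-6 alkoxide is a spectator) and supplies the future C-15 methyl carbon.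

Step 8
Reactants: 17 methylidene enone
Product: 19 (1S,4S,5R,6R,7S,11S,12S)-6-hydroxy-1,7-dimethyl-15-methylidene tetracyclic 10-ketone (H-11 cis to Me-7; H-12 cis to C-3), via lithium enolate 18 (not isolated)
Conditions: Li (4 equiv), NH3(l)/THF, t-BuOH (1 equiv), −78 °C; isoprene then NH4Cl; then NaOMe (cat.), MeOH, 20 °C
Reagents that add atoms: none
Why: Dissolving-metal (Birch-type) conjugate reduction of the tetrasubstituted enone protonates C-12 on the face cis to C-3 because ring D can only pyramidalise towards C-15 (cis-fused B/D), base equilibration sets C-11 to the more stable cis-fused B/C hydrindanone, and the isolated 1,1-disubstituted alkene is untouched.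

Step 9
Reactants: 19 methylidene ketone
Product: 20 (1S,4S,5R,6R,7S,11S,12S,15S)-6-hydroxy-1,7,15-trimethyl tetracyclic 10-ketone
Conditions: H2 (1 atm), 5% Pd/C, EtOAc, 20 °C
Reagents that add atoms: none
Why: Heterogeneous hydrogenation adds H2 to the exocyclic alkene from the convex face of the cis-fused B/D bicycle (opposite ring B), which places the new C-15 methyl cis to C-5 (15S).

Step 10
Reactants: 20 trimethyl ketone
Product: 21 (1S,4S,5R,6R,7S,11R,12S,15S)-1,7,15-trimethyl-10-methylidene tetracyclic 6-ol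
Conditions: Ph3PCH3Br (4 equiv), KHMDS (3.8 equiv), THF, 0 → 60 °C
Reagents that add atoms: methyltriphenylphosphonium bromide C[P+](c1ccccc1)(c1ccccc1)c1ccccc1.[Br-]
Why: Wittig methylenation of the remaining C-10 ketone gives the 1,1-disubstituted alkene needed for radical generation, and C-11 stays at its thermodynamic configuration.

Step 11
Reactants: 22 (R)-(2-methyloxiran-2-yl)methanol
Product: 24 (1RS)-1-[(S)-2-methyloxiran-2-yl]prop-2-en-1-ol, via aldehyde 23 (not isolated)
Conditions: (COCl)2 (1.2 equiv), DMSO (2.4 equiv), CH2Cl2, −78 °C; Et3N (3 equiv); then CH2=CHMgBr (4 equiv), THF, −78 °C; aq NH4Cl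
Reagents that add atoms: vinylmagnesium bromide C=C[Mg]Br
Why: Swern oxidation followed by Grignard addition in the same flask avoids isolating the volatile epoxy aldehyde; the quaternary epoxide centre is not touched and both carbinol epimers are used.

Step 12
Reactants: 24 epoxy allylic alcohol
Product: 25 (S)-1-(2-methyloxiran-2-yl)prop-2-en-1-one
Conditions: Dess–Martin periodinane (1.3 equiv), NaHCO3, CH2Cl2, 0 → 20 °C
Reagents that add atoms: none
Why: Buffered Dess–Martin oxidation converts both carbinol epimers into the single enone without opening the epoxide.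

Step 13
Reactants: 21 exo-methylene alcohol; 25 epoxy enone
Product: 26 (1S,4S,5R,6R,7S,10R,11R,12S,15S)-3-(6-hydroxy-1,7,10,15-tetramethyl tetracycle-10-yl)-1-[(S)-2-methyloxiran-2-yl]propan-1-one
Conditions: 25 (3 equiv), Fe(acac)3 (30 mol%), PhSiH3 (2.5 equiv), EtOH/(CH2OH)2 5:1, 60 °C
Reagents that add atoms: none
Why: Fe–H hydrogen-atom-transfer reductive olefin coupling (MHAT Giese reaction): H• adds to the methylene (creating Me-10), the tertiary C-10 radical adds to the vinyl ketone from the convex face of the cis-fused B/C bicycle, anti to C-12, which sets the C-10 quaternary centre (R), and the iron enolate is protonated by ethanol.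

Step 14
Reactants: 26 hydroxy epoxy ketone
Product: 27 (1S,4S,7R,10R,11R,12S,15S)-5(6)-ene epoxy ketone (side chain CH2CH2C(=O)-epoxide on C-10)
Conditions: Martin sulfurane (2 equiv), benzene, 20 → 50 °C
Reagents that add atoms: none
Why: Martin sulfurane dehydration of the only hydroxyl proceeds by anti-E2 elimination with H-5 (trans to the C-6 oxygen) and is regiospecific because C-7 is quaternary, so the C-5=C-6 alkene forms without cationic rearrangement.

Step 15
Reactants: 27 ene epoxy ketone
Product: 29 (2′S)-2′-hydroxy ketone (1S,4S,7R,10R,11R,12S,15S,2′S,4′S), via potassium enolate 28 (not isolated)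
Conditions: KHMDS (1.1 equiv), THF, −78 °C; then enantiopure (camphorsulfonyl)oxaziridine (1.3 equiv), −78 °C; aq NH4Cl
Reagents that add atoms: (camphorsulfonyl)oxaziridine (configuration not encoded in the SMILES) CC1(C)C2CCC13CS(=O)(=O)N4OC34C2
Why: Davis oxidation: the ketone can enolise only towards C-2′, and the (Z)-potassium enolate is hydroxylated by the chiral N-sulfonyloxaziridine under reagent control to give the 2′S alcohol.

Step 16
Reactants: 29 α-hydroxy ketone
Product: 30 target (1S,4S,7R,10R,11R,12S,15S,2′S,3′S,4′S)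
Conditions: Zn(BH4)2 (2 equiv), Et2O, −20 °C; aq NH4Cl
Reagents that add atoms: none
Why: Chelation-controlled reduction: zinc bridges the C-2′ alkoxide and the ketone and hydride attacks from the face of the small H-2′ substituent (Cram-chelate model) to give the anti 2′,3′-diol (3′S); the alkoxide chelate is expected to outweigh the weaker epoxide coordination.

## Compound list

1 | 3-methylcyclopent-2-en-1-one | CC1=CC(=O)CC1 | starting material
2 | bromomagnesium (R)-3-ethenyl-3-methylcyclopent-1-en-1-olate | C=C[C@@]1(C)CCC(O[Mg]Br)=C1 | intermediate (not isolated)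
3 | (R)-3-ethenyl-3-methylcyclopent-1-en-1-yl acetate | C=C[C@@]1(C)CCC(OC(C)=O)=C1 | intermediate
4 | (S)-3-methyl-3-(1,2,4-trioxolan-3-yl)cyclopent-1-en-1-yl acetate (trioxolane carbon unassigned) | O1COOC1[C@@]2(C)CCC(OC(C)=O)=C2 | intermediate (not isolated)
5 | (S)-3-formyl-3-methylcyclopent-1-en-1-yl acetate | O=C[C@@]1(C)CCC(OC(C)=O)=C1 | intermediate
6 | cyclopent-2-en-1-one | O=C1C=CCC1 | starting material
7 | methylzinc (S)-3-methylcyclopent-1-en-1-olate | C[C@H]1CCC(O[Zn]C)=C1 | intermediate (not isolated)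
8 | methylzinc alkoxide of the anti aldol (C-1 S; C-5 S; C-6 R; C-7 S) | C[C@H]1CCC(=O)[C@@H]1[C@@H](O[Zn]C)[C@@]1(C)CCC(OC(C)=O)=C1 | intermediate (not isolated)
9 | (S)-3-methyl-3-{(R)-[(1S,2S)-2-methyl-5-oxocyclopentyl](triethylsilyloxy)methyl}cyclopent-1-en-1-yl acetate | C[C@H]1CCC(=O)[C@@H]1[C@@H](O[Si](CC)(CC)CC)[C@@]1(C)CCC(OC(C)=O)=C1 | intermediate
10 | 2-hydroxycyclobutan-1-one (racemic) | O=C1CCC1O | starting material
11 | 1,2-bis(trimethylsilyloxy)cyclobut-1-ene | C[Si](C)(C)OC1=C(O[Si](C)(C)C)CC1 | intermediate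
12 | 2-[(2S,3S)-1-hydroxy-3-methyl-2-{(R)-[(S)-3-acetoxy-1-methylcyclopent-2-en-1-yl](triethylsilyloxy)methyl}cyclopentyl]-2-(trimethylsilyloxy)cyclobutan-1-one (carbinol and cyclobutanone α-centres unassigned) | C[C@H]1CCC(O)(C2(O[Si](C)(C)C)CCC2=O)[C@@H]1[C@@H](O[Si](CC)(CC)CC)[C@@]1(C)CCC(OC(C)=O)=C1 | intermediate (not isolated)
13 | (S)-3-{(R)-hydroxy[(6R,7S)-7-methyl-1,4-dioxospiro[4.4]nonan-6-yl]methyl}-3-methylcyclopent-1-en-1-yl acetate | C[C@H]1CCC2(C(=O)CCC2=O)[C@@H]1[C@@H](O)[C@@]1(C)CCC(OC(C)=O)=C1 | intermediate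
14 | (6R,7S)-6-{(R)-hydroxy[(S)-1-methyl-3-oxocyclopentyl]methyl}-7-methylspiro[4.4]nonane-1,4-dione | C[C@H]1CCC2(C(=O)CCC2=O)[C@@H]1[C@@H](O)[C@@]1(C)CCC(=O)C1 | intermediate (not isolated)
15 | (1S,4R,5R,6R,7S,11R,12R)-6,12-dihydroxy-1,7-dimethyl tetracyclic 10,15-dione (ring B closed; OH-12 cis to C-3) | C[C@H]1CC[C@@]23[C@@H]1[C@@H](O)[C@@]1(C)CCC(=O)[C@H]1[C@]2(O)CCC3=O | intermediate (not isolated)
16 | (1S,4R,5R,6R,7S)-6-hydroxy-1,7-dimethyl tetracyclic 11(12)-ene-10,15-dione | C[C@H]1CC[C@@]23[C@@H]1[C@@H](O)[C@@]1(C)CCC(=O)C1=C2CCC3=O | intermediate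
17 | (1S,4S,5R,6R,7S)-6-hydroxy-1,7-dimethyl-15-methylidene tetracyclic 11(12)-en-10-one | C[C@H]1CC[C@@]23[C@@H]1[C@@H](O)[C@@]1(C)CCC(=O)C1=C2CCC3=C | intermediate
18 | dilithium C-10 enolate C-6 alkoxide of 19 (H-12 cis to C-3) | C[C@H]1CC[C@@]23[C@@H]1[C@@H](O[Li])[C@@]1(C)CCC(O[Li])=C1[C@@H]2CCC3=C | intermediate (not isolated)
19 | (1S,4S,5R,6R,7S,11S,12S)-6-hydroxy-1,7-dimethyl-15-methylidene tetracyclic 10-ketone | C[C@H]1CC[C@@]23[C@@H]1[C@@H](O)[C@@]1(C)CCC(=O)[C@H]1[C@@H]2CCC3=C | intermediate
20 | (1S,4S,5R,6R,7S,11S,12S,15S)-6-hydroxy-1,7,15-trimethyl tetracyclic 10-ketone | C[C@H]1CC[C@@]23[C@@H]1[C@@H](O)[C@@]1(C)CCC(=O)[C@H]1[C@@H]2CC[C@@H]3C | intermediate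
21 | (1S,4S,5R,6R,7S,11R,12S,15S)-1,7,15-trimethyl-10-methylidene tetracyclic 6-ol | C[C@H]1CC[C@@]23[C@@H]1[C@@H](O)[C@@]1(C)CCC(=C)[C@H]1[C@@H]2CC[C@@H]3C | intermediate
22 | (R)-(2-methyloxiran-2-yl)methanol | OC[C@]1(C)CO1 | starting material
23 | (S)-2-methyloxirane-2-carbaldehyde | O=C[C@]1(C)CO1 | intermediate (not isolated)
24 | (1RS)-1-[(S)-2-methyloxiran-2-yl]prop-2-en-1-ol | C=CC(O)[C@]1(C)CO1 | intermediate
25 | (S)-1-(2-methyloxiran-2-yl)prop-2-en-1-one | C=CC(=O)[C@]1(C)CO1 | intermediate
26 | (1S,4S,5R,6R,7S,10R,11R,12S,15S)-3-(6-hydroxy-1,7,10,15-tetramethyl tetracycle-10-yl)-1-[(S)-2-methyloxiran-2-yl]propan-1-one | C[C@H]1CC[C@@]23[C@@H]1[C@@H](O)[C@@]1(C)CC[C@](C)(CCC(=O)[C@]4(C)CO4)[C@H]1[C@@H]2CC[C@@H]3C | intermediate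
27 | (1S,4S,7R,10R,11R,12S,15S)-3-(1,7,10,15-tetramethyl tetracyclic 5(6)-en-10-yl)-1-[(S)-2-methyloxiran-2-yl]propan-1-one | C[C@H]1CC[C@@]23C1=C[C@@]1(C)CC[C@](C)(CCC(=O)[C@]4(C)CO4)[C@H]1[C@@H]2CC[C@@H]3C | intermediate
28 | potassium (Z)-enolate of 27 (C-2′=C-3′) | C[C@H]1CC[C@@]23C1=C[C@@]1(C)CC[C@](C)(C/C=C(\O[K])[C@]4(C)CO4)[C@H]1[C@@H]2CC[C@@H]3C | intermediate (not isolated)
29 | (2′S)-2′-hydroxy-3′-ketone (1S,4S,7R,10R,11R,12S,15S,2′S,4′S) | C[C@H]1CC[C@@]23C1=C[C@@]1(C)CC[C@](C)(C[C@H](O)C(=O)[C@]4(C)CO4)[C@H]1[C@@H]2CC[C@@H]3C | intermediate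
30 | target (1S,4S,7R,10R,11R,12S,15S,2′S,3′S,4′S): anti-2′,3′-diol with (S)-2-methyloxirane on C-3′ | C[C@H]1CC[C@@]23C1=C[C@@]1(C)CC[C@](C)(C[C@H](O)[C@H](O)[C@]4(C)CO4)[C@H]1[C@@H]2CC[C@@H]3C | target

## Step count and risk

Total step count: 16. Longest linear sequence: 13 steps (1, 2, 3, 5, 6, 7, 8, 9, 10, 13, 14, 15, 16); steps 4 and 11–12 are side branches.

The three steps most likely to fail are step 6, step 5 and step 13.

Step 6 (the proposed new cascade) may stall at the triketone, may fail to dehydrate to the congested tetrasubstituted enone, or may pick the wrong dione carbonyl. The fallback uses known chemistry in separate operations and sets out from 13. K2CO3 (0.3 equiv) in MeOH at 0 °C cleaves the enol acetate and the triketone 14 is isolated. TsOH·H2O (20 mol%) in refluxing benzene with a Dean–Stark trap then closes ring B by the acid-catalysed enol aldol–dehydration used in the second stage of the Hajos–Parrish synthesis, passing through aldol 15. If 15 accumulates it is isolated and dehydrated with Burgess reagent. The sequence comes back to the route at 16 and makes no compound outside the list (F0).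

Step 5 (ring expansion on a hindered, α-branched ketone) may suffer slow Mukaiyama addition or E1 loss from the C-4 cation. The fallback sets out from 9 and changes the electrophile class. MeOSiMe3 with catalytic TMSOTf in CH2Cl2 at −78 °C converts the ketone into the dimethyl ketal F1. Ketals undergo the addition of 11 at −78 °C with BF3·OEt2, giving the isolable methoxy cyclobutanone adduct F2. Trifluoroacetic acid then ionises the C-4–OMe bond, the acyl shift expands the ring, and both silyl groups are lost. The sequence comes back to the route at 13.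

Step 13 (radical coupling that forms a neopentylic quaternary centre with an epoxy vinyl ketone) may fail because 25 polymerises or is reduced under Fe–H conditions. The fallback sets out from 21 and builds the epoxy ketone after the coupling. The same Fe(acac)3/PhSiH3 conditions with the robust acceptor N-methoxy-N-methylacrylamide give the Weinreb amide F3. Isopropenylmagnesium bromide (excess, THF, 0 °C) gives the isopropenyl ketone F4. Catalyst-controlled nucleophilic epoxidation (cinchona-derived primary amine salt, aq H2O2) installs the (S)-epoxide. The sequence comes back to the route at 26.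

Further compounds

F1 | step 5 | (S)-3-{(R)-[(1S,5S)-2,2-dimethoxy-5-methylcyclopentyl](triethylsilyloxy)methyl}-3-methylcyclopent-1-en-1-yl acetate | C[C@H]1CCC(OC)(OC)[C@@H]1[C@@H](O[Si](CC)(CC)CC)[C@@]1(C)CCC(OC(C)=O)=C1
F2 | step 5 | 2-[(2S,3S)-1-methoxy-3-methyl-2-{(R)-[(S)-3-acetoxy-1-methylcyclopent-2-en-1-yl](triethylsilyloxy)methyl}cyclopentyl]-2-(trimethylsilyloxy)cyclobutan-1-one (two new centres unassigned) | C[C@H]1CCC(OC)(C2(O[Si](C)(C)C)CCC2=O)[C@@H]1[C@@H](O[Si](CC)(CC)CC)[C@@]1(C)CCC(OC(C)=O)=C1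
F0 | step 6 | none | none
F3 | step 13 | 3-(6-hydroxy-1,7,10,15-tetramethyl tetracycle-10-yl)-N-methoxy-N-methylpropanamide (core configured as in 26) | C[C@H]1CC[C@@]23[C@@H]1[C@@H](O)[C@@]1(C)CC[C@](C)(CCC(=O)N(C)OC)[C@H]1[C@@H]2CC[C@@H]3C
F4 | step 13 | 5-(6-hydroxy-1,7,10,15-tetramethyl tetracycle-10-yl)-2-methylpent-1-en-3-one (core configured as in 26) | C[C@H]1CC[C@@]23[C@@H]1[C@@H](O)[C@@]1(C)CC[C@](C)(CCC(=O)C(C)=C)[C@H]1[C@@H]2CC[C@@H]3C
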